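## Retrosynthetic overview

1. Target 11 ⇒ (S)-diol 9 by acylation of the primary hydroxyl only with palmitoyl chloride.
2. Diol 9 ⇒ triol 7 by periodate excision of a sacrificial Me2C(OH) carbon and reduction; 7 ⇒ hydroxy diester 6 by exhaustive MeMgBr addition.
3. Key disconnection: the indole C3–C bond of 6 ⇒ 5-prenylindole 3 + meso dimethyl cis-epoxysuccinate 5. A catalytic, enantiotopos-selective Friedel–Crafts opening of the meso-epoxide sets the only stereocentre of the target.
4. 3 ⇒ 5-bromoindole 1 + prenylstannane 2 (Stille); 5 ⇒ cis-epoxysuccinic acid 4 (esterification).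
5. Ring order: no ring is built. The indole is bought intact, and the only other ring, the oxirane of 4, is bought and opened in the key step.

Assumption: the sense of induction of the Sc(OTf)3/Ph-pybox catalyst in step 3 cannot be predicted with certainty; the enantiomer of the ligand (both are equally available) that proves to give 6 is used.

## Route

Step 1
Reactants: 1 5-bromo-1H-indole; 2 tributyl(3-methylbut-2-en-1-yl)stannane
Product: 3 5-(3-methylbut-2-en-1-yl)-1H-indole
Conditions: Pd(PPh3)4 (5 mol %), DMF, 100 °C
Reagents that add atoms: none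
Why: Stille cross-coupling, in which zerovalent palladium inserts into the C–Br bond, the prenyl group is transmetalated from tin and reductive elimination at the unsubstituted allyl terminus gives the linear prenyl arene, the free N–H being tolerated.

Step 2
Reactants: 4 cis-epoxysuccinic acid, (2R,3S)-oxirane-2,3-dicarboxylic acid (meso)
Product: 5 dimethyl (2R,3S)-oxirane-2,3-dicarboxylate (meso)
Conditions: MeI (2.5 equiv), K2CO3, DMF, rt
Reagents that add atoms: iodomethane, CI
Why: Carboxylate O-alkylation (SN2 on MeI) under weakly basic, non-acidic conditions esterifies both acids without opening the oxirane or touching its cis geometry.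

Step 3
Reactants: 3 5-(3-methylbut-2-en-1-yl)-1H-indole; 5 dimethyl (2R,3S)-oxirane-2,3-dicarboxylate (1.3 equiv)
Product: 6 dimethyl (2S,3S)-2-hydroxy-3-[5-(3-methylbut-2-en-1-yl)-1H-indol-3-yl]butanedioate
Conditions: Sc(OTf)3 (10 mol %), Ph-pybox [2,6-bis(4-phenyl-4,5-dihydrooxazol-2-yl)pyridine] (12 mol %, the enantiomer that delivers the (2S,3S)-diester), 4 Å molecular sieves, CH2Cl2, −20 °C to rt
Reagents that add atoms: none
Why: Proposed new method: the cis-diester chelates the chiral trivalent scandium–pybox Lewis acid through the oxirane oxygen and the ester carbonyls, which makes the two mirror-related C–O bonds diastereotopic, and indole C3 attacks the (R)-configured oxirane carbon in an SN2 Friedel–Crafts alkylation from the face opposite to oxygen (inversion there, retention at the carbinol carbon), giving the (2S,3S) product and thereby the (S) stereocentre of the target; the closest known reaction types are the chiral Lewis acid-catalysed enantioselective ring-opening of meso-epoxides by indoles, Sc(OTf)3–pybox Friedel–Crafts alkylations of indoles with chelating electrophiles, and the opening of epoxysuccinates at the carbon next to the ester by heteroatom and cuprate nucleophiles.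

Step 4
Reactants: 6 dimethyl (2S,3S)-2-hydroxy-3-[5-(3-methylbut-2-en-1-yl)-1H-indol-3-yl]butanedioate
Product: 7 (3S,4S)-2,5-dimethyl-4-[5-(3-methylbut-2-en-1-yl)-1H-indol-3-yl]hexane-2,3,5-triol
Conditions: MeMgBr (8 equiv), LaCl3·2LiCl (30 mol %), THF, −20 °C to rt; aq NH4Cl
Reagents that add atoms: methylmagnesium bromide, C[Mg]Br
Why: Double Grignard addition to each ester gives the two tertiary carbinols after N–H and O–H are deprotonated first, and the resulting dianion together with the low-basicity lanthanum-activated reagent disfavours enolisation at the indole-bearing carbon, so both stereocentres are kept.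

Step 5
Reactants: 7 (3S,4S)-2,5-dimethyl-4-[5-(3-methylbut-2-en-1-yl)-1H-indol-3-yl]hexane-2,3,5-triol
Product: 9 (2S)-3-methyl-2-[5-(3-methylbut-2-en-1-yl)-1H-indol-3-yl]butane-1,3-diol, via hydroxy aldehyde 8 (not isolated)
Conditions: NaIO4 (1.1 equiv), THF/NaH2PO4–Na2HPO4 buffer (pH 7), 0 °C, 20 min; then NaBH4 (excess), EtOH, 0 °C, same pot
Reagents that add atoms: none
Why: Malaprade glycol cleavage cuts only the vicinal C2/C3 diol (the C5 tertiary hydroxyl is 1,3-related and inert) to aldehyde 8 and acetone, and immediate NaBH4 reduction at 0 °C and neutral pH outruns enolisation and retro-aldol, so the stereocentre from step 3 is carried over unchanged (its descriptor reads 4S in 7, 2R in 8 and 2S in 9 only because the CIP priorities change).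

Step 6
Reactants: 9 (2S)-3-methyl-2-[5-(3-methylbut-2-en-1-yl)-1H-indol-3-yl]butane-1,3-diol; 10 hexadecanoyl chloride (1.05 equiv)
Product: 11 (2S)-3-hydroxy-3-methyl-2-[5-(3-methylbut-2-en-1-yl)-1H-indol-3-yl]butyl hexadecanoate (CNP0125367.1)
Conditions: pyridine, CH2Cl2, −20 to 0 °C
Reagents that add atoms: none
Why: Acylation with an acid chloride and pyridine (no DMAP) is far faster at the primary hydroxyl than at the tertiary hydroxyl or the indole N–H, and the stereocentre is not involved.

## Compound list

1 | 5-bromo-1H-indole | Brc1ccc2[nH]ccc2c1 | starting material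
2 | tributyl(3-methylbut-2-en-1-yl)stannane | CCCC[Sn](CCCC)(CCCC)CC=C(C)C | starting material
3 | 5-(3-methylbut-2-en-1-yl)-1H-indole | CC(C)=CCc1ccc2[nH]ccc2c1 | intermediate
4 | cis-epoxysuccinic acid, (2R,3S)-oxirane-2,3-dicarboxylic acid | OC(=O)[C@H]1O[C@H]1C(=O)O | starting material
5 | dimethyl (2R,3S)-oxirane-2,3-dicarboxylate | COC(=O)[C@H]1O[C@H]1C(=O)OC | intermediate
6 | dimethyl (2S,3S)-2-hydroxy-3-[5-(3-methylbut-2-en-1-yl)-1H-indol-3-yl]butanedioate | COC(=O)[C@@H](O)[C@H](c1c[nH]c2ccc(CC=C(C)C)cc12)C(=O)OC | intermediate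
7 | (3S,4S)-2,5-dimethyl-4-[5-(3-methylbut-2-en-1-yl)-1H-indol-3-yl]hexane-2,3,5-triol | CC(C)(O)[C@@H](O)[C@H](c1c[nH]c2ccc(CC=C(C)C)cc12)C(C)(C)O | intermediate
8 | (2R)-3-hydroxy-3-methyl-2-[5-(3-methylbut-2-en-1-yl)-1H-indol-3-yl]butanal | O=C[C@H](c1c[nH]c2ccc(CC=C(C)C)cc12)C(C)(C)O | intermediate
9 | (2S)-3-methyl-2-[5-(3-methylbut-2-en-1-yl)-1H-indol-3-yl]butane-1,3-diol | OC[C@H](c1c[nH]c2ccc(CC=C(C)C)cc12)C(C)(C)O | intermediate
10 | hexadecanoyl chloride | CCCCCCCCCCCCCCCC(=O)Cl | starting material
11 | (2S)-3-hydroxy-3-methyl-2-[5-(3-methylbut-2-en-1-yl)-1H-indol-3-yl]butyl hexadecanoate | CCCCCCCCCCCCCCCC(=O)OC[C@H](c1c[nH]c2ccc(CC=C(C)C)cc12)C(C)(C)O | target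

## Step count and risks

Total steps: 6. Longest linear sequence: 5 steps (1, 3, 4, 5, 6 from 5-bromoindole; equally 2, 3, 4, 5, 6 from cis-epoxysuccinic acid).

Steps most likely to fail:

Step 3 (key step). The electron-poor oxirane may open sluggishly, the malate-like product may sequester the catalyst, and the level and sense of enantiotopos selection are untested. The fallback moves stereocontrol from the catalyst to the substrate and sets out from 3. Compound 3 is alkylated under achiral Sc(OTf)3 catalysis (CH2Cl2 or hexafluoroisopropanol) with the enantiopure C2-symmetric trans-epoxide diethyl (2R,3R)-oxirane-2,3-dicarboxylate F1 (commercial, also available from diethyl L-tartrate). Its two oxirane carbons are equivalent, so SN2 inversion at either one gives diethyl (2R,3S)-2-hydroxy-3-[5-(3-methylbut-2-en-1-yl)-1H-indol-3-yl]butanedioate F2 with the required (S) configuration at the indole-bearing carbon. MeMgBr as in step 4 then gives (3R,4S)-2,5-dimethyl-4-[5-(3-methylbut-2-en-1-yl)-1H-indol-3-yl]hexane-2,3,5-triol F3. F3 differs from 7 only at the carbinol centre, which is destroyed in the NaIO4 cleavage, so the sequence comes back to the route at aldehyde 8 and continues to 9.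

Step 5. Aldehyde 8 has an enolisable α-hydrogen next to the indole and a tertiary β-hydroxyl (racemisation, retro-aldol), and NaIO4 can slowly oxidise the indole. The fallback sets out from 7 and comes back at 9. The cleavage to 8 is kept, but the stereocentre is no longer relayed: 8 is deliberately left to racemise in buffer at pH 7.5–8 and is reduced under dynamic kinetic resolution by an (S)-selective alcohol dehydrogenase (ketoreductase screen, NADPH recycled with glucose and glucose dehydrogenase). The enzyme then sets the configuration of 9, and any loss of optical purity at the aldehyde stage becomes irrelevant. No new compound is made.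

Step 4. The magnesium aldolate of the malate-type diester can fragment by retro-aldol or stall as a chelate, and the indole-bearing carbon can epimerise. Any epimer shows up as a diastereomer of 7 and can be removed there by chromatography or crystallisation. The fallback removes the aldolate altogether; it sets out from 6 and comes back at 7. Compound 6 is silylated at the secondary hydroxyl (TBSCl, imidazole, DMF) to dimethyl (2S,3S)-2-[(tert-butyldimethylsilyl)oxy]-3-[5-(3-methylbut-2-en-1-yl)-1H-indol-3-yl]butanedioate F4. MeMgBr then gives (3S,4S)-3-[(tert-butyldimethylsilyl)oxy]-2,5-dimethyl-4-[5-(3-methylbut-2-en-1-yl)-1H-indol-3-yl]hexane-2,5-diol F5, and Bu4NF in THF releases 7.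

## Further compounds

F1 | step 3 | diethyl (2R,3R)-oxirane-2,3-dicarboxylate | CCOC(=O)[C@@H]1O[C@H]1C(=O)OCC
F2 | step 3 | diethyl (2R,3S)-2-hydroxy-3-[5-(3-methylbut-2-en-1-yl)-1H-indol-3-yl]butanedioate | CCOC(=O)[C@H](O)[C@H](c1c[nH]c2ccc(CC=C(C)C)cc12)C(=O)OCC
F3 | step 3 | (3R,4S)-2,5-dimethyl-4-[5-(3-methylbut-2-en-1-yl)-1H-indol-3-yl]hexane-2,3,5-triol | CC(C)(O)[C@H](O)[C@H](c1c[nH]c2ccc(CC=C(C)C)cc12)C(C)(C)O
F4 | step 4 | dimethyl (2S,3S)-2-[(tert-butyldimethylsilyl)oxy]-3-[5-(3-methylbut-2-en-1-yl)-1H-indol-3-yl]butanedioate | COC(=O)[C@@H](O[Si](C)(C)C(C)(C)C)[C@H](c1c[nH]c2ccc(CC=C(C)C)cc12)C(=O)OC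
F5 | step 4 | (3S,4S)-3-[(tert-butyldimethylsilyl)oxy]-2,5-dimethyl-4-[5-(3-methylbut-2-en-1-yl)-1H-indol-3-yl]hexane-2,5-diol | CC(C)(O)[C@@H](O[Si](C)(C)C(C)(C)C)[C@H](c1c[nH]c2ccc(CC=C(C)C)cc12)C(C)(C)O
F0 | step 5 | none | none
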